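A direct plan would make the diarylmethane from two molecules of 3-bromo-4-hydroxybenzaldehyde (A1): reduction and double acetylation would give benzylic acetate A2, which in TfOH/HFIP would benzylate a second A1 ortho to its OH to give A3.
The catechol would then have to come from an ipso-hydroxylation of A3 with 2-iodoxybenzoic acid to o-quinol A4 and an acid-induced 1,2-benzyl shift to aldehyde A5, before a last borohydride reduction with acetate removal.
Weakest would be (a) the hydroxylation with 1,2-benzyl shift: it has no precedent, and the site of oxygen delivery, the migration terminus and the competition with benzyl loss or o-quinol dimerisation would be left to chance on the most advanced material.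
(b) The Friedel–Crafts benzylation: the nucleophile is a phenol deactivated by para-CHO and ortho-Br, so a large excess, a forcing acid and O-benzylation or oligomers would have to be accepted.
(c) The reduction/acetylation prelude and the final re-reduction: three of five steps would only change oxidation level or protecting groups and add no skeletal bond.

**Plan of the new route**
Ring A is numbered C1 (CH2OH), C2 (CH2Ar), C3 (OH), C4 (OH), C5 (Br), C6 (H). It carries two benzylic carbons on the neighbours C1 and C2 and an OH on C4, para to C1. Joining the CH2OH oxygen to the diarylmethane carbon in thought gives a 3-aryl-1,3-dihydro-2-benzofuran-4,5-diol, which is the retron of an intramolecular furan–alkyne Diels–Alder reaction.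
Retrosynthesis: cut that benzylic C–O bond (forward: ionic hydrogenation), exchange C3–OH for CHO (forward: Dakin), then cut ring A bonds C1–C2 and C3–C4. This leaves a 4-bromofurfuryl ether (C1, C6, C5, C4 and the C4 oxygen) and an ynal (C2, C3), assembled from the ring B aldehyde, an acetylene acetal and a furfuryl bromide.
Ring order: ring B and the furan are bought. The benzene ring A and a temporary dihydrofuran ring arise together in the cycloaddition, and the dihydrofuran ring is cut in the last step to free CH2OH and the diarylmethane CH2 at once.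
The weak steps vanish: the diarylmethane carbon is the aldehyde carbon of ring B from the start, so there is no Friedel–Crafts reaction on a deactivated phenol. The C4 oxygen is the furan oxygen and the C3 oxygen replaces the formyl group that activated the dienophile, so there is no hydroxylation with rearrangement. The C5 bromine comes with the furan.

Key step: step 6

Remark: compounds 1, 3 and 5 are taken to be commercial. The target has no stereocentre; the single stereocentre of the intermediates (the ether carbon that bears ring B) is carried as the racemate and becomes CH2 in the last step.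

**Step 1**
Reactants: 1 3-bromo-4-hydroxybenzaldehyde
Product: 2 3-bromo-4-[(4-methoxybenzyl)oxy]benzaldehyde
Conditions: PMBCl (1.1 equiv), K2CO3 (1.5 equiv), DMF, 50 °C
Reagents that add atoms: 4-methoxybenzyl chloride, COc1ccc(CCl)cc1
Why: Williamson O-alkylation of the phenoxide; the PMB ether should withstand the acetylide, the alkoxide and the peroxide used later and is removed by the acid of the last step.

**Step 2**
Reactants: 2 3-bromo-4-[(4-methoxybenzyl)oxy]benzaldehyde; 3 3,3-diethoxyprop-1-yne
Product: 4 racemic 1-{3-bromo-4-[(4-methoxybenzyl)oxy]phenyl}-4,4-diethoxybut-2-yn-1-ol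
Conditions: 3 (1.3 equiv), n-BuLi (1.2 equiv), THF, −78 °C; then 2, −78 → −20 °C; aq. NH4Cl
Reagents that add atoms: none
Why: 1,2-Addition of a lithium acetylide to an aryl aldehyde, with the alkyne in excess over n-BuLi so that no base is left for Br/Li exchange; the carbinol stereocentre forms as the racemate, which is of no consequence because this carbon ends as the diarylmethane CH2.

**Step 3**
Reactants: 5 4-bromofuran-2-carbaldehyde
Product: 6 (4-bromofuran-2-yl)methanol
Conditions: NaBH4 (0.5 equiv), MeOH, 0 °C
Reagents that add atoms: none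
Why: Borohydride reduction of a heteroaryl aldehyde, which should leave the C–Br bond untouched.

**Step 4**
Reactants: 6 (4-bromofuran-2-yl)methanol
Product: 7 4-bromo-2-(bromomethyl)furan
Conditions: PBr3 (0.4 equiv), Et2O, 0 °C; cold aq. NaHCO3 wash; dried solution used at once
Reagents that add atoms: phosphorus tribromide, BrP(Br)Br
Why: Conversion of a primary furfuryl alcohol into its bromide with PBr3 (SN2 on the phosphite ester); the ring bromine lowers the tendency of the furfuryl bromide to ionise, and it is not stored.

**Step 5**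
Reactants: 4 racemic 1-{3-bromo-4-[(4-methoxybenzyl)oxy]phenyl}-4,4-diethoxybut-2-yn-1-ol; 7 4-bromo-2-(bromomethyl)furan
Product: 8 racemic 4-bromo-2-{[(1-{3-bromo-4-[(4-methoxybenzyl)oxy]phenyl}-4,4-diethoxybut-2-yn-1-yl)oxy]methyl}furan
Conditions: NaH (1.1 equiv), THF, 0 °C; then 7 (1.2 equiv), Bu4NI (5 mol %), 0 °C → rt
Reagents that add atoms: none
Why: Williamson etherification of the secondary sodium alkoxide with a reactive furfuryl bromide; only a slight excess of base is used so that the propargylic ether is not isomerised to the allene.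

**Step 6**
Reactants: 8 racemic 4-bromo-2-{[(1-{3-bromo-4-[(4-methoxybenzyl)oxy]phenyl}-4,4-diethoxybut-2-yn-1-yl)oxy]methyl}furan
Product: 11 racemic 6-bromo-3-{3-bromo-4-[(4-methoxybenzyl)oxy]phenyl}-5-hydroxy-1,3-dihydro-2-benzofuran-4-carbaldehyde, via ynal 9 (not isolated), via oxa-bridged cycloadduct 10 (not isolated)
Conditions: 88% aq. HCO2H, CH2Cl2, 0 °C → rt; then PhMe, 80 °C
Reagents that add atoms: water, O
Why: Aqueous formic acid should hydrolyse the diethyl acetal to ynal 9, whose formyl-activated triple bond is held by the three-atom C–O–C tether over the furan and adds across furan C2 and C5 in an intramolecular [4+2] cycloaddition to give the 7-oxanorbornadiene 10; acid then breaks the oxygen bridge at the fully substituted bridgehead (allylic cation) and loss of the proton from the other bridgehead gives the phenol. The closest known reaction type is the intramolecular Diels–Alder reaction of furans with carbonyl-activated alkynes in furfuryl propargyl ethers, followed by acid-induced isomerisation of the 7-oxanorbornadiene to a phenol. The carbocycle of ring A is closed by the cycloaddition (bonds C1–C2 and C3–C4 of ring A) and made aromatic by the bridge opening, and the dihydrofuran ring is closed in the same cycloaddition as the five-membered ring that the tether imposes. The two bridgehead stereocentres of 10 form without control relative to the carbinol carbon, but both are erased on aromatisation, and the remaining carbon that bears ring B stays racemic until it becomes CH2 in step 8. Regioselectivity is needed in two places: the tether allows only the bond from furan C2 to the alkyne carbon next to the carbinol, which puts CHO on C3 and Br on C5, and only the hydrogen-bearing bridgehead can keep the oxygen and aromatise, which puts OH on C4. Halogen substituents on the furan are known to favour intramolecular furan Diels–Alder reactions, and the formyl group that activates the dienophile is the handle for the next step.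

**Step 7**
Reactants: 11 racemic 6-bromo-3-{3-bromo-4-[(4-methoxybenzyl)oxy]phenyl}-5-hydroxy-1,3-dihydro-2-benzofuran-4-carbaldehyde
Product: 13 racemic 6-bromo-3-{3-bromo-4-[(4-methoxybenzyl)oxy]phenyl}-1,3-dihydro-2-benzofuran-4,5-diol, via aryl formate 12 (not isolated)
Conditions: 30% H2O2 (1.3 equiv), aq. NaOH (2.5 equiv), THF, 0 °C, Ar; aq. NaH2PO4 to pH 5
Reagents that add atoms: hydrogen peroxide, OO
Why: Dakin oxidation: hydroperoxide adds to the aldehyde of the o-hydroxybenzaldehyde, the electron-rich aryl group migrates to oxygen and the formate is hydrolysed in the flask, so the second catechol oxygen should arrive exactly at the carbon that carried the formyl group (C3 of ring A) with no regiochemical choice.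

**Step 8**
Reactants: 13 racemic 6-bromo-3-{3-bromo-4-[(4-methoxybenzyl)oxy]phenyl}-1,3-dihydro-2-benzofuran-4,5-diol
Product: 15 6-bromo-3-[(3-bromo-4-hydroxyphenyl)methyl]-4-(hydroxymethyl)benzene-1,2-diol (CNP0232913.0), via ring-opened PMB ether 14 (not isolated)
Conditions: Et3SiH (6 equiv), TFA/CH2Cl2 (1:10), −20 → 0 °C; then MeOH, NaHCO3
Reagents that add atoms: none
Why: Ionic hydrogenation: TFA should ionise the doubly benzylic C–O bond of the cyclic ether (a cation flanked by the ortho-hydroxyl of ring A and the para-alkoxy group of ring B) far faster than the primary C–O bond, Et3SiH reduces the cation to the diarylmethane CH2 and thereby frees the CH2OH, and the same acid removes the PMB ether, whose cation is reduced as well; the stereocentre disappears.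

**Compound list**
1 | 3-bromo-4-hydroxybenzaldehyde | O=Cc1ccc(O)c(Br)c1 | starting material
2 | 3-bromo-4-[(4-methoxybenzyl)oxy]benzaldehyde | COc1ccc(COc2ccc(C=O)cc2Br)cc1 | intermediate
3 | 3,3-diethoxyprop-1-yne | CCOC(OCC)C#C | starting material
4 | racemic 1-{3-bromo-4-[(4-methoxybenzyl)oxy]phenyl}-4,4-diethoxybut-2-yn-1-ol | CCOC(OCC)C#CC(O)c1ccc(OCc2ccc(OC)cc2)c(Br)c1 | intermediate
5 | 4-bromofuran-2-carbaldehyde | O=Cc1cc(Br)co1 | starting material
6 | (4-bromofuran-2-yl)methanol | OCc1cc(Br)co1 | intermediate
7 | 4-bromo-2-(bromomethyl)furan | BrCc1cc(Br)co1 | intermediate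
8 | racemic 4-bromo-2-{[(1-{3-bromo-4-[(4-methoxybenzyl)oxy]phenyl}-4,4-diethoxybut-2-yn-1-yl)oxy]methyl}furan | CCOC(OCC)C#CC(OCc1cc(Br)co1)c1ccc(OCc2ccc(OC)cc2)c(Br)c1 | intermediate
9 | racemic 4-{3-bromo-4-[(4-methoxybenzyl)oxy]phenyl}-4-[(4-bromofuran-2-yl)methoxy]but-2-ynal | O=CC#CC(OCc1cc(Br)co1)c1ccc(OCc2ccc(OC)cc2)c(Br)c1 | intermediate (not isolated)
10 | 6-bromo-3-{3-bromo-4-[(4-methoxybenzyl)oxy]phenyl}-5,7a-epoxy-1,3,5,7a-tetrahydro-2-benzofuran-4-carbaldehyde (oxa-bridged cycloadduct, mixture of racemic diastereomers) | O=CC1=C2C(c5ccc(OCc6ccc(OC)cc6)c(Br)c5)OCC23OC1C(Br)=C3 | intermediate (not isolated)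
11 | racemic 6-bromo-3-{3-bromo-4-[(4-methoxybenzyl)oxy]phenyl}-5-hydroxy-1,3-dihydro-2-benzofuran-4-carbaldehyde | O=Cc1c(O)c(Br)cc2COC(c3ccc(OCc4ccc(OC)cc4)c(Br)c3)c12 | intermediate
12 | racemic 6-bromo-3-{3-bromo-4-[(4-methoxybenzyl)oxy]phenyl}-5-hydroxy-1,3-dihydro-2-benzofuran-4-yl formate | O=COc1c(O)c(Br)cc2COC(c3ccc(OCc4ccc(OC)cc4)c(Br)c3)c12 | intermediate (not isolated)
13 | racemic 6-bromo-3-{3-bromo-4-[(4-methoxybenzyl)oxy]phenyl}-1,3-dihydro-2-benzofuran-4,5-diol | Oc1c(O)c(Br)cc2COC(c3ccc(OCc4ccc(OC)cc4)c(Br)c3)c12 | intermediate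
14 | 6-bromo-3-{3-bromo-4-[(4-methoxybenzyl)oxy]benzyl}-4-(hydroxymethyl)benzene-1,2-diol | OCc1cc(Br)c(O)c(O)c1Cc1ccc(OCc2ccc(OC)cc2)c(Br)c1 | intermediate (not isolated)
15 | 6-bromo-3-[(3-bromo-4-hydroxyphenyl)methyl]-4-(hydroxymethyl)benzene-1,2-diol | OCc1cc(Br)c(O)c(O)c1Cc1ccc(O)c(Br)c1 | target

**Step count and risks**
Total steps: 8. Longest linear sequence: 6 steps (1, 2, 5, 6, 7, 8; the furan branch 3, 4, 5, 6, 7, 8 is equally long).

Steps most likely to fail:

Step 6. The acid that unmasks the ynal could ionise the benzylic or the furfuryl C–O bond or remove the PMB group before the cycloaddition, or the opening of the oxygen bridge could stall. The fallback would build ring A by a gold-catalysed furan–alkyne phenol synthesis that needs neither acid nor an ynal. Setting out from 2, ethynylmagnesium bromide (THF, 0 °C) would give racemic 1-{3-bromo-4-[(4-methoxybenzyl)oxy]phenyl}prop-2-yn-1-ol F1. NaH and 7 (THF, 0 °C → rt) would give racemic 4-bromo-2-{[(1-{3-bromo-4-[(4-methoxybenzyl)oxy]phenyl}prop-2-yn-1-yl)oxy]methyl}furan F2. Ph3PAuNTf2 (5 mol %, a complex of monovalent gold; CH2Cl2, rt) should cycloisomerise F2 to racemic 6-bromo-3-{3-bromo-4-[(4-methoxybenzyl)oxy]phenyl}-1,3-dihydro-2-benzofuran-4-ol F3, in which the furan oxygen ends on C3 of ring A. Ortho-oxygenation of F3 with 2-iodoxybenzoic acid (DMF, rt) and reduction of the o-quinone with aq. Na2S2O4 would come back to the route at 13; oxygen delivery to the free ortho position rather than the substituted one is the uncertain point of this fallback.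

Step 8. Once freed, the CH2OH group sits para to the C4 hydroxyl, so it could ionise in TFA and be reduced further to a methyl group, or the PMB cation could alkylate the catechol ring. The fallback would deactivate ring A before the ionisation. Setting out from 13, Ac2O/pyridine/DMAP (CH2Cl2, 0 °C) would give racemic 6-bromo-3-{3-bromo-4-[(4-methoxybenzyl)oxy]phenyl}-1,3-dihydro-2-benzofuran-4,5-diyl diacetate F4. Et3SiH/TFA (CH2Cl2, 0 °C → rt) should open the ether, now driven only by ring B, and remove the PMB group to give 6-bromo-3-(3-bromo-4-hydroxybenzyl)-4-(hydroxymethyl)-1,2-phenylene diacetate F5, whose primary alcohol is no longer activated. K2CO3 in degassed MeOH (0 °C, Ar; AcOH to pH 5) would come back to the route at 15.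

Step 7. The electron-rich catechol could be oxidised further in alkaline peroxide, or hydroperoxide could add only slowly to the hindered, hydrogen-bonded aldehyde. The fallback would use a peracid Baeyer–Villiger oxidation on the silyl ether, so that the catechol is set free only after the oxidant is gone. Setting out from 11, TBSOTf/2,6-lutidine (CH2Cl2, 0 °C) would give racemic 6-bromo-3-{3-bromo-4-[(4-methoxybenzyl)oxy]phenyl}-5-[(tert-butyldimethylsilyl)oxy]-1,3-dihydro-2-benzofuran-4-carbaldehyde F6. mCPBA/NaHCO3 (CH2Cl2, 0 °C → rt) should give racemic 6-bromo-3-{3-bromo-4-[(4-methoxybenzyl)oxy]phenyl}-5-[(tert-butyldimethylsilyl)oxy]-1,3-dihydro-2-benzofuran-4-yl formate F7. K2CO3 in degassed MeOH (0 °C → rt) would cleave the formate and the aryl silyl ether and come back to the route at 13.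

**Further compounds**
F1 | step 6 | racemic 1-{3-bromo-4-[(4-methoxybenzyl)oxy]phenyl}prop-2-yn-1-ol | C#CC(O)c1ccc(OCc2ccc(OC)cc2)c(Br)c1
F2 | step 6 | racemic 4-bromo-2-{[(1-{3-bromo-4-[(4-methoxybenzyl)oxy]phenyl}prop-2-yn-1-yl)oxy]methyl}furan | C#CC(OCc1cc(Br)co1)c1ccc(OCc2ccc(OC)cc2)c(Br)c1
F3 | step 6 | racemic 6-bromo-3-{3-bromo-4-[(4-methoxybenzyl)oxy]phenyl}-1,3-dihydro-2-benzofuran-4-ol | Oc1cc(Br)cc2COC(c3ccc(OCc4ccc(OC)cc4)c(Br)c3)c12
F4 | step 8 | racemic 6-bromo-3-{3-bromo-4-[(4-methoxybenzyl)oxy]phenyl}-1,3-dihydro-2-benzofuran-4,5-diyl diacetate | CC(=O)Oc1c(OC(C)=O)c(Br)cc2COC(c3ccc(OCc4ccc(OC)cc4)c(Br)c3)c12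
F5 | step 8 | 6-bromo-3-(3-bromo-4-hydroxybenzyl)-4-(hydroxymethyl)-1,2-phenylene diacetate | OCc1cc(Br)c(OC(C)=O)c(OC(C)=O)c1Cc1ccc(O)c(Br)c1
F6 | step 7 | racemic 6-bromo-3-{3-bromo-4-[(4-methoxybenzyl)oxy]phenyl}-5-[(tert-butyldimethylsilyl)oxy]-1,3-dihydro-2-benzofuran-4-carbaldehyde | O=Cc1c(O[Si](C)(C)C(C)(C)C)c(Br)cc2COC(c3ccc(OCc4ccc(OC)cc4)c(Br)c3)c12
F7 | step 7 | racemic 6-bromo-3-{3-bromo-4-[(4-methoxybenzyl)oxy]phenyl}-5-[(tert-butyldimethylsilyl)oxy]-1,3-dihydro-2-benzofuran-4-yl formate | O=COc1c(O[Si](C)(C)C(C)(C)C)c(Br)cc2COC(c3ccc(OCc4ccc(OC)cc4)c(Br)c3)c12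
A1 | direct plan | 3-bromo-4-hydroxybenzaldehyde | O=Cc1ccc(O)c(Br)c1
A2 | direct plan | 4-(acetoxymethyl)-2-bromophenyl acetate | CC(=O)OCc1ccc(OC(C)=O)c(Br)c1
A3 | direct plan | 2-bromo-4-(3-bromo-5-formyl-2-hydroxybenzyl)phenyl acetate | CC(=O)Oc1ccc(Cc2cc(C=O)cc(Br)c2O)cc1Br
A4 | direct plan | racemic 2-bromo-4-[(3-bromo-5-formyl-1-hydroxy-2-oxocyclohexa-3,5-dien-1-yl)methyl]phenyl acetate | O=C1C(Br)=CC(C=O)=CC1(O)Cc1ccc(OC(C)=O)c(Br)c1
A5 | direct plan | 2-bromo-4-(4-bromo-6-formyl-2,3-dihydroxybenzyl)phenyl acetate | CC(=O)Oc1ccc(Cc2c(C=O)cc(Br)c(O)c2O)cc1Br
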